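Ring C of the flavanonol is closed at the C3–C4 bond. The precursor is an open-chain aryl ether in which the ring-A aldehyde is the future C4 and an N-acyloxyphthalimide sits one carbon beyond the acetoxy-bearing future C3. In one operation an NHC-catalysed decarboxylative radical acylation turns the aldehyde into a ketyl radical and the activated ester into the C3 α-acetoxy radical. Their recombination forms the pyranone ring, the C4 ketone and the C3 stereocentre. The step exploits the aryl ketone C4 next to the oxygen-bearing C3, with the C2 aryl-ether stereocentre, installed from an enantiopure phenylglycidate, steering the 2,3-trans relationship.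

Key step: step 9

Remark: methyl (2R,3S)-3-phenylglycidate is taken as a commercial, enantiopure starting material. The acetoxy-bearing carbon of the acid chain passes through a planar radical, so only the benzylic aryl-ether centre has to be carried in defined form up to the key step.

Step 1
Reactants: 1 phloroglucinol
Product: 2 3,5-bis(methoxymethoxy)phenol
Conditions: MOMCl (2.0 equiv), i-Pr2NEt, DMF, 0 °C to rt
Reagents that add atoms: chloromethyl methyl ether, COCCl
Why: Williamson-type O-alkylation under stoichiometry control should cap two of the three equivalent phenols, the bis-ether being separated by chromatography from mono- and tris-ether.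

Step 2
Reactants: 2 3,5-bis(methoxymethoxy)phenol
Product: 3 [3,5-bis(methoxymethoxy)phenoxy]triisopropylsilane
Conditions: TIPSCl, imidazole, DMF, rt
Reagents that add atoms: triisopropylsilyl chloride, CC(C)[Si](Cl)(C(C)C)C(C)C
Why: Silyl ether formation masks the third oxygen as a bulky, non-directing group that is orthogonal to the two acetals.

Step 3
Reactants: 3 [3,5-bis(methoxymethoxy)phenoxy]triisopropylsilane
Product: 6 3,5-bis(methoxymethoxy)-4-(3-methylbut-2-en-1-yl)phenol, via aryllithium 4 (not isolated), via prenylated silyl ether 5 (not isolated)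
Conditions: n-BuLi, THF, 0 °C; CuI (10 mol %), prenyl bromide, −78 °C to rt; then TBAF, rt; aq. NH4Cl
Reagents that add atoms: prenyl bromide (1-bromo-3-methylbut-2-ene), CC(C)=CCBr
Why: Directed ortho-metalation should place lithium on the carbon between the two cooperating MOM ethers (the TIPS ether shields its own ortho positions), the aryllithium is alkylated by prenyl bromide, and fluoride cleaves the silyl ether in the same pot.

Step 4
Reactants: 6 3,5-bis(methoxymethoxy)-4-(3-methylbut-2-en-1-yl)phenol
Product: 8 6-hydroxy-2,4-bis(methoxymethoxy)-3-(3-methylbut-2-en-1-yl)benzaldehyde, via hydroxymethylphenol 7 (not isolated)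
Conditions: MgCl2, Et3N, (CH2O)n, MeCN, reflux
Reagents that add atoms: paraformaldehyde (as formaldehyde), C=O
Why: In this magnesium-mediated ortho-formylation (Casnati–Skattebøl) the magnesium phenoxide delivers formaldehyde to an ortho carbon and a second formaldehyde oxidises the hydroxymethyl intermediate by hydride transfer, and since both ortho positions are equivalent only one aldehyde can form.

Step 5
Reactants: 8 6-hydroxy-2,4-bis(methoxymethoxy)-3-(3-methylbut-2-en-1-yl)benzaldehyde; 9 methyl (2R,3S)-3-phenyloxirane-2-carboxylate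
Product: 10 methyl (2R,3R)-3-[2-formyl-3,5-bis(methoxymethoxy)-4-(3-methylbut-2-en-1-yl)phenoxy]-2-hydroxy-3-phenylpropanoate
Conditions: Cs2CO3 (0.3 equiv), DMF, 60 °C
Reagents that add atoms: none
Why: Base-catalysed SN2 opening of the trans-glycidic ester by the phenoxide at the benzylic C3, favoured over attack next to the ester, should proceed with inversion (3S to 3R) and so fix the configuration of the future C2, while C2 of the ester is untouched.

Step 6
Reactants: 10 methyl (2R,3R)-3-[2-formyl-3,5-bis(methoxymethoxy)-4-(3-methylbut-2-en-1-yl)phenoxy]-2-hydroxy-3-phenylpropanoate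
Product: 11 (2R,3R)-3-[2-formyl-3,5-bis(methoxymethoxy)-4-(3-methylbut-2-en-1-yl)phenoxy]-2-hydroxy-3-phenylpropanoic acid
Conditions: LiOH·H2O, THF–H2O, 0 °C to rt; then 1 M HCl to pH 3, 0 °C
Reagents that add atoms: lithium hydroxide, [Li+].[OH-]
Why: Saponification of the methyl ester should be faster than any reaction of the non-enolisable aryl aldehyde or of the acetals, and the benzylic ether centre is not acidic.

Step 7
Reactants: 11 (2R,3R)-3-[2-formyl-3,5-bis(methoxymethoxy)-4-(3-methylbut-2-en-1-yl)phenoxy]-2-hydroxy-3-phenylpropanoic acid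
Product: 12 (2R,3R)-2-acetoxy-3-[2-formyl-3,5-bis(methoxymethoxy)-4-(3-methylbut-2-en-1-yl)phenoxy]-3-phenylpropanoic acid
Conditions: Ac2O, pyridine, DMAP (cat.), CH2Cl2, 0 °C to rt; aqueous work-up
Reagents that add atoms: acetic anhydride, CC(=O)OC(C)=O
Why: O-Acetylation of the only free hydroxyl installs the acetate of the target, and any mixed anhydride at the acid is hydrolysed on work-up.

Step 8
Reactants: 12 (2R,3R)-2-acetoxy-3-[2-formyl-3,5-bis(methoxymethoxy)-4-(3-methylbut-2-en-1-yl)phenoxy]-3-phenylpropanoic acid
Product: 13 1,3-dioxoisoindolin-2-yl (2R,3R)-2-acetoxy-3-[2-formyl-3,5-bis(methoxymethoxy)-4-(3-methylbut-2-en-1-yl)phenoxy]-3-phenylpropanoate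
Conditions: N-hydroxyphthalimide, DIC, DMAP (5 mol %), CH2Cl2, 0 °C to rt
Reagents that add atoms: N-hydroxyphthalimide, O=C1c2ccccc2C(=O)N1O
Why: Steglich-type carbodiimide esterification should give the redox-active ester under near-neutral conditions that leave the aldehyde, the acetate and the β-aryloxy group in place.

Step 9
Reactants: 13 1,3-dioxoisoindolin-2-yl (2R,3R)-2-acetoxy-3-[2-formyl-3,5-bis(methoxymethoxy)-4-(3-methylbut-2-en-1-yl)phenoxy]-3-phenylpropanoate
Product: 14 (2R,3R)-5,7-bis(methoxymethoxy)-6-(3-methylbut-2-en-1-yl)-4-oxo-2-phenyl-3,4-dihydro-2H-chromen-3-yl acetate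
Conditions: 3-(2,6-diisopropylphenyl)-5,6,7,8-tetrahydro-4H-cyclohepta[d]thiazol-3-ium tetrafluoroborate (15 mol %), Cs2CO3 (15 mol %), degassed DMSO, rt to 40 °C, argon
Reagents that add atoms: none
Why: The thiazol-2-ylidene adds to the ring-A aldehyde (future C4) to give the Breslow intermediate, whose enolate transfers one electron to the tethered N-acyloxyphthalimide; loss of phthalimide anion and CO2 then leaves an α-acetoxyalkyl radical at C3 and the catalyst-bound ketyl radical at C4 in the same molecule. Their recombination forms the C3–C4 bond and collapse of the resulting alkoxide releases the carbene and the C4 ketone; the closest known reaction type is the NHC-catalysed decarboxylative radical acylation of aryl aldehydes with N-acyloxyphthalimides, together with the NHC radical cascades of O-allyl salicylaldehydes that close chroman-4-ones at this same bond by ketyl–alkyl radical recombination. Ring C closes by collapse of a 1,6-biradical (C4 and C3 joined through C4a, C8a, O1 and C2) to the six-membered pyranone. The only new stereocentre, C3, is set under substrate control by the adjacent C2 centre: in the half-chair-like arrangement of the closing ring the C2 phenyl and the C3 acetoxy group both take pseudo-equatorial positions, which should favour the 2,3-trans (3R) isomer. The step needs recombination to outrun β-scission of the C2–O1 bond and base-induced loss of the aryloxide from the activated ester, which the tether (making electron transfer and recombination intramolecular), the low base loading and the mild temperature should secure; C2 is neither a radical nor an enolisable centre in the precursor, so its configuration is carried through.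

Step 10
Reactants: 14 (2R,3R)-5,7-bis(methoxymethoxy)-6-(3-methylbut-2-en-1-yl)-4-oxo-2-phenyl-3,4-dihydro-2H-chromen-3-yl acetate
Product: 16 (2R,3R)-5,7-dihydroxy-6-(3-methylbut-2-en-1-yl)-4-oxo-2-phenyl-3,4-dihydro-2H-chromen-3-yl acetate, via bis(trimethylsilyl) ether 15 (not isolated)
Conditions: TMSOTf, 2,2′-bipyridyl, MeCN, 0 °C to rt; then H2O
Reagents that add atoms: none
Why: Silyl triflate/bipyridyl cleavage of aryl MOM ethers converts the acetals under non-protic, near-neutral conditions into aryl trimethylsilyl ethers that hydrolyse on addition of water, which should leave the C3 acetate, the prenyl alkene and both stereocentres untouched.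

Compound list
1 | phloroglucinol (benzene-1,3,5-triol) | Oc1cc(O)cc(O)c1 | starting material
2 | 3,5-bis(methoxymethoxy)phenol | COCOc1cc(O)cc(OCOC)c1 | intermediate
3 | [3,5-bis(methoxymethoxy)phenoxy]triisopropylsilane | CC(C)[Si](Oc1cc(OCOC)cc(OCOC)c1)(C(C)C)C(C)C | intermediate
4 | [2,6-bis(methoxymethoxy)-4-(triisopropylsilyloxy)phenyl]lithium (formed in the flask) | [Li]c1c(OCOC)cc(O[Si](C(C)C)(C(C)C)C(C)C)cc1OCOC | intermediate
5 | [3,5-bis(methoxymethoxy)-4-(3-methylbut-2-en-1-yl)phenoxy]triisopropylsilane (formed in the flask) | CC(C)=CCc1c(OCOC)cc(O[Si](C(C)C)(C(C)C)C(C)C)cc1OCOC | intermediate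
6 | 3,5-bis(methoxymethoxy)-4-(3-methylbut-2-en-1-yl)phenol | CC(C)=CCc1c(OCOC)cc(O)cc1OCOC | intermediate
7 | 2-(hydroxymethyl)-3,5-bis(methoxymethoxy)-4-(3-methylbut-2-en-1-yl)phenol (formed in the flask) | CC(C)=CCc1c(OCOC)cc(O)c(CO)c1OCOC | intermediate
8 | 6-hydroxy-2,4-bis(methoxymethoxy)-3-(3-methylbut-2-en-1-yl)benzaldehyde | CC(C)=CCc1c(OCOC)cc(O)c(C=O)c1OCOC | intermediate
9 | methyl (2R,3S)-3-phenyloxirane-2-carboxylate (trans) | COC(=O)[C@@H]1O[C@H]1c1ccccc1 | starting material
10 | methyl (2R,3R)-3-[2-formyl-3,5-bis(methoxymethoxy)-4-(3-methylbut-2-en-1-yl)phenoxy]-2-hydroxy-3-phenylpropanoate | COC(=O)[C@H](O)[C@H](Oc1cc(OCOC)c(CC=C(C)C)c(OCOC)c1C=O)c1ccccc1 | intermediate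
11 | (2R,3R)-3-[2-formyl-3,5-bis(methoxymethoxy)-4-(3-methylbut-2-en-1-yl)phenoxy]-2-hydroxy-3-phenylpropanoic acid | OC(=O)[C@H](O)[C@H](Oc1cc(OCOC)c(CC=C(C)C)c(OCOC)c1C=O)c1ccccc1 | intermediate
12 | (2R,3R)-2-acetoxy-3-[2-formyl-3,5-bis(methoxymethoxy)-4-(3-methylbut-2-en-1-yl)phenoxy]-3-phenylpropanoic acid | OC(=O)[C@H](OC(C)=O)[C@H](Oc1cc(OCOC)c(CC=C(C)C)c(OCOC)c1C=O)c1ccccc1 | intermediate
13 | 1,3-dioxoisoindolin-2-yl (2R,3R)-2-acetoxy-3-[2-formyl-3,5-bis(methoxymethoxy)-4-(3-methylbut-2-en-1-yl)phenoxy]-3-phenylpropanoate | O=C(ON1C(=O)c2ccccc2C1=O)[C@H](OC(C)=O)[C@H](Oc1cc(OCOC)c(CC=C(C)C)c(OCOC)c1C=O)c1ccccc1 | intermediate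
14 | (2R,3R)-5,7-bis(methoxymethoxy)-6-(3-methylbut-2-en-1-yl)-4-oxo-2-phenyl-3,4-dihydro-2H-chromen-3-yl acetate | CC(=O)O[C@H]1C(=O)c2c(cc(OCOC)c(CC=C(C)C)c2OCOC)O[C@@H]1c1ccccc1 | intermediate
15 | (2R,3R)-6-(3-methylbut-2-en-1-yl)-4-oxo-2-phenyl-5,7-bis(trimethylsilyloxy)-3,4-dihydro-2H-chromen-3-yl acetate (formed in the flask) | CC(=O)O[C@H]1C(=O)c2c(cc(O[Si](C)(C)C)c(CC=C(C)C)c2O[Si](C)(C)C)O[C@@H]1c1ccccc1 | intermediate
16 | (2R,3R)-5,7-dihydroxy-6-(3-methylbut-2-en-1-yl)-4-oxo-2-phenyl-3,4-dihydro-2H-chromen-3-yl acetate | CC(=O)O[C@H]1C(=O)c2c(cc(O)c(CC=C(C)C)c2O)O[C@@H]1c1ccccc1 | target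

Total step count: 10. Longest linear sequence: 10 steps (1 to 16); epoxide 9 enters as a purchased building block in step 5.

Steps most likely to fail

Step 9. Carbene addition to the electron-rich, doubly ortho-substituted aldehyde may be too slow, so that base-induced β-elimination of the aryloxide from the activated ester or β-scission of the C3 radical takes over. The radical recombination may also show poor facial selectivity at C3, and the basic medium may open the product ring at O1–C2 and erode the C2 configuration. Fallback: ring C is closed instead by acylation of the aromatic ring, with both stereocentres taken directly from the glycidate. It sets out from phenol 6 and epoxide 9. Cs2CO3-catalysed opening (DMF, 60 °C) by the unhindered phenol should give methyl (2R,3R)-3-[3,5-bis(methoxymethoxy)-4-(3-methylbut-2-en-1-yl)phenoxy]-2-hydroxy-3-phenylpropanoate F1. Saponification (LiOH, THF–H2O) should give (2R,3R)-3-[3,5-bis(methoxymethoxy)-4-(3-methylbut-2-en-1-yl)phenoxy]-2-hydroxy-3-phenylpropanoic acid F2, and acetylation (Ac2O, pyridine) (2R,3R)-2-acetoxy-3-[3,5-bis(methoxymethoxy)-4-(3-methylbut-2-en-1-yl)phenoxy]-3-phenylpropanoic acid F3. Intramolecular Friedel–Crafts acylation of F3 at either of the two equivalent ortho carbons of the phloroglucinol ether (trifluoroacetic anhydride, 2,6-di-tert-butyl-4-methylpyridine, CH2Cl2, 0 °C) should then give 14 with both centres retained. The route resumes at 14.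

Step 5. The hydrogen-bonded, hindered phenoxide may react sluggishly, attack may occur in part at the carbon next to the ester, or ionisation at the benzylic carbon may erode stereospecificity. Fallback: Mitsunobu etherification, which activates an alcohol partner instead of using an epoxide electrophile. It sets out from 8, which is coupled with commercial methyl (2R,3S)-2,3-dihydroxy-3-phenylpropanoate (COC(=O)[C@H](O)[C@@H](O)c1ccccc1) under PPh3, DIAD, toluene, 0 °C to rt. In syn-2,3-dihydroxy esters the C3 hydroxyl is the one that reacts, and inversion at this benzylic carbon (3S to 3R) should give hydroxy ester 10 directly. The route resumes at 10.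

Step 10. Loss of the C3 acetate, incomplete cleavage of the hindered C5 acetal, or ring opening at O1–C2 with epimerisation may occur during removal of the two acetal groups. Fallback: global deprotection followed by re-differentiation of the three hydroxyls. It sets out from 14. HCl in MeOH (40 °C) should remove both MOM groups and the acetate to give (2R,3R)-3,5,7-trihydroxy-6-(3-methylbut-2-en-1-yl)-2-phenyl-2,3-dihydro-4H-chromen-4-one F4. Peracetylation (Ac2O, pyridine) should give (2R,3R)-6-(3-methylbut-2-en-1-yl)-4-oxo-2-phenyl-3,4-dihydro-2H-chromene-3,5,7-triyl triacetate F5. Chemoselective cleavage of the two aryl acetates (NH4OAc, MeOH–H2O, rt), which are far more labile than the secondary alkyl acetate, should then return the route at target 16.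

Further compounds
F1 | step 9 | methyl (2R,3R)-3-[3,5-bis(methoxymethoxy)-4-(3-methylbut-2-en-1-yl)phenoxy]-2-hydroxy-3-phenylpropanoate | COC(=O)[C@H](O)[C@H](Oc1cc(OCOC)c(CC=C(C)C)c(OCOC)c1)c1ccccc1
F2 | step 9 | (2R,3R)-3-[3,5-bis(methoxymethoxy)-4-(3-methylbut-2-en-1-yl)phenoxy]-2-hydroxy-3-phenylpropanoic acid | OC(=O)[C@H](O)[C@H](Oc1cc(OCOC)c(CC=C(C)C)c(OCOC)c1)c1ccccc1
F3 | step 9 | (2R,3R)-2-acetoxy-3-[3,5-bis(methoxymethoxy)-4-(3-methylbut-2-en-1-yl)phenoxy]-3-phenylpropanoic acid | OC(=O)[C@H](OC(C)=O)[C@H](Oc1cc(OCOC)c(CC=C(C)C)c(OCOC)c1)c1ccccc1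
F0 | step 5 | none | none
F4 | step 10 | (2R,3R)-3,5,7-trihydroxy-6-(3-methylbut-2-en-1-yl)-2-phenyl-2,3-dihydro-4H-chromen-4-one | O[C@H]1C(=O)c2c(cc(O)c(CC=C(C)C)c2O)O[C@@H]1c1ccccc1
F5 | step 10 | (2R,3R)-6-(3-methylbut-2-en-1-yl)-4-oxo-2-phenyl-3,4-dihydro-2H-chromene-3,5,7-triyl triacetate | CC(=O)O[C@H]1C(=O)c2c(cc(OC(C)=O)c(CC=C(C)C)c2OC(C)=O)O[C@@H]1c1ccccc1
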